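1. Numbering used throughout: C1 (ring C=O), C2=C3 (CH3 on C3), cyclobutane C4–C5–C11–C10, then C6 (CH3 and C12H2O), C7, C8, C9; β is the face of the small ring that carries the C10 methyl, α the other face.
2. Cuts, last to first: the three ester C–O bonds; C7–C8 of the seven-membered ring (aldol); C2=C3 of the cyclohexenone (ring-closing metathesis); C5–C11 of the cyclobutane (Wolff contraction of a 2-diazocyclopentanone); C5–C6 and C4–C3 on a cyclopentenone.
3. Feature that allows the key cut: the cyclobutane carries the C1 carbonyl on C11, next to C5, and its arms on C5 (α), C4 (β) and C10 (C9 α) alternate faces, so returning C1 to the ring between C11 and C5 gives a cyclopentanone whose centres come from ordinary enone chemistry.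
4. Forward order of rings: cyclopentanone → cyclobutane → bicyclo[3.1.1]heptenone → seven-membered ring; the acyl groups go on last.
5. Stereochemistry: C10 by catalytic asymmetric conjugate addition; C4 and C5 by anti addition and anti alkylation; C6 by convex-face alkylation of a cis-fused lactone; C11 by equilibration; C7 and C9 by two hydroxyl-directed reductions relayed from C12–OH.

Key step: step 12

Remark: the target is read as the (4R,5S,6S,7R,9R,10R,11R) isomer in the numbering above, with (Z)-2-methylbut-2-enoate (angelate) on O12, and 4-methoxybenzyl chloromethyl ether is taken to be an available reagent.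

Route

Step 1
Reactants: 1 3-methylcyclopent-2-en-1-one; 2 ethynyltrimethylsilane
Product: 4 (R)-3-methyl-3-[1-(trimethylsilyl)ethenyl]cyclopentan-1-one, via vinylalane 3 (not isolated)
Conditions: i-Bu2AlH, hexanes, 55 °C; then 1, Cu(OTf)2 (5 mol %), chiral sulfonate-bearing imidazolinium salt (NHC precursor, 5 mol %), THF, −78 → −50 °C
Reagents that add atoms: none
Why: Copper–NHC-catalysed asymmetric conjugate addition of a silyl-substituted vinylalane to a β-methyl cyclic enone is an established route to quaternary centres; the ligand enantiomer is chosen to give C10 as R, and the 1-silylvinyl group serves both as a masked acetyl (C9, C8) and as the bulky group that later steers C4.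

Step 2
Reactants: 4 (R)-3-methyl-3-[1-(trimethylsilyl)ethenyl]cyclopentan-1-one
Product: 6 (S)-4-methyl-4-[1-(trimethylsilyl)ethenyl]cyclopent-2-en-1-one, via silyl enol ether 5 (not isolated)
Conditions: LiN(i-Pr)2, TMSCl, THF, −78 °C; then Pd(OAc)2 (1.05 equiv), MeCN, rt
Reagents that add atoms: none
Why: Kinetic deprotonation takes place at C5, away from quaternary C10, and the Saegusa–Ito oxidation can only desaturate C5–C4, so a single enone forms and C10 is untouched.

Step 3
Reactants: 6 (S)-4-methyl-4-[1-(trimethylsilyl)ethenyl]cyclopent-2-en-1-one; 7 isopropenylmagnesium bromide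
Product: 8 silyl enol ether (C1–OSiMe3; C1=C5; isopropenyl β on C4)
Conditions: CuBr·SMe2 (10 mol %), TMSCl, THF, −78 °C
Reagents that add atoms: chlorotrimethylsilane, C[Si](C)(C)Cl
Why: In this TMSCl-accelerated copper-catalysed conjugate addition the isopropenyl group enters C4 anti to the much larger 1-silylvinyl group on C10 (hence cis to the C10 methyl), and the C1–C5 enolate is trapped regiospecifically as its silyl ether.

Step 4
Reactants: 8 silyl enol ether; 9 methyl bromoacetate
Product: 11 keto ester (CH2CO2Me α on C5), via lithium enolate 10 (not isolated)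
Conditions: MeLi, THF, 0 °C; then 9, HMPA, −78 → −20 °C
Reagents that add atoms: none
Why: Methyllithium releases the regio-defined lithium enolate, and its SN2 alkylation by the reactive α-bromo ester occurs at C5 anti to the neighbouring isopropenyl group, which sets C5 with its side chain α (enolate alkylation).

Step 5
Reactants: 11 keto ester
Product: 13 cis-fused γ-lactone (C7(=O)–O–C1 on the α face), via hydroxy ester 12 (not isolated)
Conditions: LiBH(s-Bu)3 (L-Selectride), THF, −78 °C → rt
Reagents that add atoms: none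
Why: The bulky borohydride attacks C1 from the β face, anti to the C5 side chain (the selectivity known for 2,3-trans-disubstituted cyclopentanones), so the C1 alkoxide is cis to the ester arm and closes the cis-fused lactone by transesterification.

Step 6
Reactants: 13 cis-fused γ-lactone
Product: 15 α-methyl lactone (C6 methyl exo), via lithium enolate 14 (not isolated)
Conditions: LiN(i-Pr)2, THF, −78 °C; then MeI, −78 → −40 °C
Reagents that add atoms: iodomethane, CI
Why: Lactone enolate alkylation (SN2) on the convex face introduces the C6 methyl; its configuration is immaterial because C6 is enolised again in step 7.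

Step 7
Reactants: 15 α-methyl lactone
Product: 17 lactone with quaternary C6 (CH2OPMB exo; CH3 endo), via lithium enolate 16 (not isolated)
Conditions: LiN(i-Pr)2, THF/HMPA, −78 °C; then 4-methoxybenzyl chloromethyl ether, −78 → −20 °C
Reagents that add atoms: 4-methoxybenzyl chloromethyl ether, COc1ccc(COCCl)cc1
Why: The second enolate alkylation brings the alkoxymethyl electrophile in from the convex face of the cis-fused bicycle (syn to H-5, away from C4 and the α-silylvinyl group on C10), which fixes the C6 quaternary centre as required.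

Step 8
Reactants: 17 quaternary lactone
Product: 18 diol (C7H2OH; α-OH on C1)
Conditions: LiAlH4, THF, 0 °C → rt
Reagents that add atoms: none
Why: Hydride reduction of the lactone gives the primary C7 and secondary C1 alcohols without touching the alkenes, the vinylsilane or the PMB ether.

Step 9
Reactants: 18 diol
Product: 19 C7 tert-butyldimethylsilyl ether
Conditions: TBSCl, imidazole, CH2Cl2, 0 °C
Reagents that add atoms: tert-butylchlorodimethylsilane, CC(C)(C)[Si](C)(C)Cl
Why: Silylation discriminates the primary C7 hydroxyl from the hindered secondary C1 hydroxyl (selective protection).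

Step 10
Reactants: 19 silyl ether alcohol
Product: 20 cyclopentanone (C1=O)
Conditions: Dess–Martin periodinane, NaHCO3, CH2Cl2, rt
Reagents that add atoms: none
Why: Dess–Martin oxidation restores the C1 ketone under near-neutral conditions, and C5 remains in its thermodynamically preferred trans relation to C4.

Step 11
Reactants: 20 cyclopentanone
Product: 22 2-diazocyclopentanone (C11=N2), via trifluoroacetyl ketone 21 (not isolated)
Conditions: LiN(SiMe3)2, CF3CO2CH2CF3, THF, −78 °C, 5% HCl quench; then MsN3, Et3N, H2O, MeCN, rt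
Reagents that add atoms: methanesulfonyl azide, CS(=O)(=O)N=[N+]=[N-]
Why: In this detrifluoroacetylative Regitz diazo transfer the kinetic enolate forms at the C11 methylene (C5 is a hindered methine), is trifluoroacetylated, and the activated diketone exchanges its acyl group for the diazo group.

Step 12
Reactants: 22 2-diazocyclopentanone
Product: 25 methyl cyclobutanecarboxylate (CO2Me β on C11), via ketene 23 (not isolated), via epimeric ester 24 (not isolated)
Conditions: hν (365 nm), MeOH, rt; then NaOMe (0.2 equiv), MeOH, 50 °C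
Reagents that add atoms: methanol, CO
Why: Direct irradiation expels N2 from the s-cis-locked cyclic diazoketone and, in a concerted Wolff rearrangement, C5 shifts from C1 to the carbene carbon C11, forming the C5–C11 bond while C1 leaves the ring as a ketene that methanol traps as the ester. The closest known reaction type is the photochemical Wolff ring contraction of 2-diazocycloalkanones to ring-contracted carboxylates, including cyclobutanecarboxylates from 2-diazocyclopentanones. The cyclobutane therefore closes by a 1,2-alkyl shift (ring contraction), not by cyclisation of an open chain, and the migrating C5 keeps its configuration, so the C5, C4 and C10 relationships made on the cyclopentanone reappear unchanged. The only new stereocentre, C11, arises on protonation of the ketene-derived enol and is then settled thermodynamically by NaOMe, which puts the ester on the β face, trans to the α arms on C5 and C10 and cis to the C4 isopropenyl group as the later ring closure requires. The step needs rearrangement to outrun carbene O–H or C–H insertion; the locked s-cis geometry, direct unsensitised excitation and the absence of hydrogen on C10 secure this, and loss of N2 pays for the added ring strain.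

Step 13
Reactants: 25 methyl cyclobutanecarboxylate
Product: 26 N-methoxy-N-methylamide (Weinreb amide)
Conditions: MeNHOMe·HCl, i-PrMgCl, THF, −20 °C → rt
Reagents that add atoms: N,O-dimethylhydroxylamine hydrochloride, CNOC.Cl
Why: Aminolysis of the only ester by the chloromagnesium amide of N,O-dimethylhydroxylamine (Weinreb amide synthesis) proceeds without disturbing the thermodynamically preferred C11 configuration.

Step 14
Reactants: 26 Weinreb amide; 27 vinylmagnesium bromide
Product: 28 vinyl ketone (C11–C(=O)CH=CH2)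
Conditions: THF, 0 °C; inverse quench into cold 1 M HCl
Reagents that add atoms: none
Why: Grignard addition to a Weinreb amide stops at the chelated tetrahedral intermediate, so the vinyl ketone is released only on the cold acidic quench, which also keeps the freed amine from adding back.

Step 15
Reactants: 28 vinyl ketone
Product: 29 bicyclo[3.1.1]heptenone (C1=O; C2=C3–CH3)
Conditions: second-generation Grubbs catalyst (10 mol %), toluene (2 mM), 80 °C, argon sparge
Reagents that add atoms: none
Why: Ring-closing metathesis of the cis-1,3 (both β) vinyl ketone and isopropenyl groups expels ethene and forms the trisubstituted C2=C3 enone, while the vinylsilane and the other α-face groups cannot reach the carbene.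

Step 16
Reactants: 29 bicyclic enone
Product: 31 keto alcohol (C10 acetyl; C7H2OH), via epoxysilane 30 (not isolated)
Conditions: mCPBA, NaHCO3, CH2Cl2, 0 °C → rt; then 1 M HCl, THF/MeOH, rt
Reagents that add atoms: water, O
Why: The electron-poor enone is inert to the peracid, so Prilezhaev epoxidation is confined to the vinylsilane; acid hydrolysis of the α,β-epoxysilane with Peterson-type loss of silicon (epoxide oxygen leaves with silicon, carbonyl oxygen comes from water) unmasks the C9 methyl ketone, and the same acid removes the primary TBS ether.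

Step 17
Reactants: 31 keto alcohol
Product: 32 keto aldehyde (C7H=O)
Conditions: Dess–Martin periodinane, NaHCO3, CH2Cl2, rt
Reagents that add atoms: none
Why: Dess–Martin oxidation converts the neopentyl primary alcohol into a non-enolisable aldehyde that cannot epimerise at C6.

Step 18
Reactants: 32 keto aldehyde
Product: 33 tricyclic β-hydroxy ketone (C7–OH as both epimers; C9=O)
Conditions: LiN(SiMe3)2 (1.05 equiv), THF, −78 °C; AcOH quench at −78 °C
Reagents that add atoms: none
Why: In this intramolecular aldol addition the kinetic enolate of the methyl ketone (C8) attacks the C7 aldehyde, which the cis-1,3 (both α) arrangement of the two arms holds nearby, and closes the seven-membered ring; C7 is left uncontrolled because step 19 erases it.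

Step 19
Reactants: 33 β-hydroxy ketone
Product: 34 tricyclic β-diketone (C7=O; C9=O)
Conditions: Dess–Martin periodinane, CH2Cl2, rt
Reagents that add atoms: none
Why: Dess–Martin oxidation of the aldol mixture converges both C7 epimers onto one β-diketone, so that C7 and C9 can be set afresh by reduction.

Step 20
Reactants: 34 β-diketone
Product: 35 hydroxymethyl diketone (C12–OH)
Conditions: DDQ, CH2Cl2/pH 7 buffer, 0 °C → rt
Reagents that add atoms: none
Why: Oxidative cleavage of the electron-rich 4-methoxybenzyl ether by DDQ frees C12–OH without affecting the enone or the diketone.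

Step 21
Reactants: 35 hydroxymethyl diketone
Product: 36 triol (C12–OH; 7R-OH; 9R-OH)
Conditions: Me4NBH(OAc)3 (6 equiv), MeCN/AcOH 1:1, −30 °C → rt
Reagents that add atoms: none
Why: Two hydroxyl-directed (Evans–Saksena) reductions run in one flask: the C12 alkoxyborohydride delivers hydride to C7 from the face of the CH2O arm (C7–OH trans to C12), and the new C7 alkoxyborohydride then delivers hydride across the ring to C9 from its own face (1,3-anti diol), while the enone, which has no neighbouring hydroxyl, is not reduced.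

Step 22
Reactants: 36 triol
Product: 37 C12,C7-acetonide
Conditions: Me2C(OMe)2, PPTS (cat.), acetone, rt
Reagents that add atoms: 2,2-dimethoxypropane, COC(C)(C)OC
Why: In this acetonide formation only the C12/C7 1,3-diol can be bridged, because the C7 and C9 hydroxyls are trans on the ring, so C9–OH stays free.

Step 23
Reactants: 37 acetonide; 38 3-methylbut-2-enoyl chloride
Product: 39 C9 senecioate acetonide
Conditions: pyridine, DMAP (cat.), CH2Cl2, 0 °C → rt
Reagents that add atoms: none
Why: DMAP-catalysed acylation esterifies the only free hydroxyl, and the weak base pyridine limits vinylketene formation and hence deconjugation of the acyl group.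

Step 24
Reactants: 39 senecioate acetonide
Product: 40 C9 senecioate diol (C12–OH; C7–OH)
Conditions: AcOH/H2O 4:1, 40 °C
Reagents that add atoms: none
Why: Mild acid hydrolysis removes the acetonide, and the trans relation of O7 and O9 on the ring rules out acyl migration.

Step 25
Reactants: 40 senecioate diol; 41 angelic acid ((Z)-2-methylbut-2-enoic acid)
Product: 43 C12 angelate (C7–OH free), via mixed anhydride 42 (not isolated)
Conditions: 2,4,6-trichlorobenzoyl chloride, Et3N, toluene, rt; then 40, toluene, 60 °C (no DMAP)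
Reagents that add atoms: none
Why: Yamaguchi esterification through the mixed anhydride, run without DMAP to avoid Z to E isomerisation, acylates the primary C12 hydroxyl ahead of the hindered secondary C7 hydroxyl.

Step 26
Reactants: 43 angelate alcohol
Product: 44 target (C12 angelate; C9 senecioate; C7 acetate)
Conditions: Ac2O, DMAP, pyridine, CH2Cl2, rt
Reagents that add atoms: acetic anhydride, CC(=O)OC(C)=O
Why: DMAP-catalysed acetylation of the last, hindered secondary hydroxyl completes the target without affecting any stereocentre or the angelate geometry.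

Compound list

1 | 3-methylcyclopent-2-en-1-one | CC1=CC(=O)CC1 | starting material
2 | ethynyltrimethylsilane | C#C[Si](C)(C)C | starting material
3 | diisobutyl[1-(trimethylsilyl)ethenyl]aluminium | CC(C)C[Al](CC(C)C)C(=C)[Si](C)(C)C | intermediate
4 | (R)-3-methyl-3-[1-(trimethylsilyl)ethenyl]cyclopentan-1-one | O=C1C[C@](C)(C(=C)[Si](C)(C)C)CC1 | intermediate
5 | (R)-C1=C5 trimethylsilyl enol ether of 4 | C[Si](C)(C)OC1=CC[C@@](C)(C(=C)[Si](C)(C)C)C1 | intermediate
6 | (S)-4-methyl-4-[1-(trimethylsilyl)ethenyl]cyclopent-2-en-1-one | O=C1C=C[C@@](C)(C(=C)[Si](C)(C)C)C1 | intermediate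
7 | isopropenylmagnesium bromide | CC(=C)[Mg]Br | starting material
8 | C1=C5 trimethylsilyl enol ether; isopropenyl β on C4; CH3 β and 1-silylvinyl α on C10 | C[Si](C)(C)OC1=C[C@H](C(C)=C)[C@@](C)(C(=C)[Si](C)(C)C)C1 | intermediate
9 | methyl bromoacetate | COC(=O)CBr | starting material
10 | lithium enolate corresponding to 8 | [Li]OC1=C[C@H](C(C)=C)[C@@](C)(C(=C)[Si](C)(C)C)C1 | intermediate
11 | keto ester: cyclopentanone (C1=O) with CH2CO2Me α on C5, isopropenyl β on C4, CH3 β and 1-silylvinyl α on C10 | COC(=O)C[C@@H]1C(=O)C[C@](C)(C(=C)[Si](C)(C)C)[C@H]1C(C)=C | intermediate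
12 | hydroxy ester: 11 with α-OH on C1 | COC(=O)C[C@@H]1[C@H](O)C[C@](C)(C(=C)[Si](C)(C)C)[C@H]1C(C)=C | intermediate
13 | cis-fused γ-lactone (C7(=O)–O–C1, C6H2) on the α face | O=C1C[C@@H]2[C@H](O1)C[C@](C)(C(=C)[Si](C)(C)C)[C@H]2C(C)=C | intermediate
14 | lithium enolate of lactone 13 | [Li]OC1=C[C@@H]2[C@H](O1)C[C@](C)(C(=C)[Si](C)(C)C)[C@H]2C(C)=C | intermediate
15 | lactone with exo methyl on C6 | O=C1[C@H](C)[C@@H]2[C@H](O1)C[C@](C)(C(=C)[Si](C)(C)C)[C@H]2C(C)=C | intermediate
16 | lithium enolate of lactone 15 | [Li]OC1=C(C)[C@@H]2[C@H](O1)C[C@](C)(C(=C)[Si](C)(C)C)[C@H]2C(C)=C | intermediate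
17 | lactone with quaternary C6: CH2O-(4-methoxybenzyl) exo (syn to H-5), CH3 endo | O=C1[C@](C)(COCc3ccc(OC)cc3)[C@@H]2[C@H](O1)C[C@](C)(C(=C)[Si](C)(C)C)[C@H]2C(C)=C | intermediate
18 | diol: C7H2OH and α-OH on C1 | OC[C@](C)(COCc1ccc(OC)cc1)[C@@H]2[C@H](O)C[C@](C)(C(=C)[Si](C)(C)C)[C@H]2C(C)=C | intermediate
19 | C7 tert-butyldimethylsilyl ether of 18 | CC(C)(C)[Si](C)(C)OC[C@](C)(COCc1ccc(OC)cc1)[C@@H]2[C@H](O)C[C@](C)(C(=C)[Si](C)(C)C)[C@H]2C(C)=C | intermediate
20 | cyclopentanone (C1=O) with the fully substituted C6 arm on C5 | CC(C)(C)[Si](C)(C)OC[C@](C)(COCc1ccc(OC)cc1)[C@@H]2C(=O)C[C@](C)(C(=C)[Si](C)(C)C)[C@H]2C(C)=C | intermediate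
21 | C11-trifluoroacetyl derivative of 20 | CC(C)(C)[Si](C)(C)OC[C@](C)(COCc1ccc(OC)cc1)[C@@H]2C(=O)C(C(=O)C(F)(F)F)[C@](C)(C(=C)[Si](C)(C)C)[C@H]2C(C)=C | intermediate
22 | 2-diazocyclopentanone (C1=O, C11=N2), (4R,5R,6S,10R) | CC(C)(C)[Si](C)(C)OC[C@](C)(COCc1ccc(OC)cc1)[C@@H]2C(=O)C(=[N+]=[N-])[C@](C)(C(=C)[Si](C)(C)C)[C@H]2C(C)=C | intermediate
23 | cyclobutylidene ketene (C11=C1=O) | CC(C)(C)[Si](C)(C)OC[C@](C)(COCc1ccc(OC)cc1)[C@@H]2C(=C=O)[C@](C)(C(=C)[Si](C)(C)C)[C@H]2C(C)=C | intermediate
24 | methyl cyclobutanecarboxylate with CO2Me α on C11 (C11 epimer of 25) | CC(C)(C)[Si](C)(C)OC[C@](C)(COCc1ccc(OC)cc1)[C@@H]2[C@H](C(=O)OC)[C@](C)(C(=C)[Si](C)(C)C)[C@H]2C(C)=C | intermediate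
25 | methyl cyclobutanecarboxylate with CO2Me β on C11, (4R,5S,6S,10R,11R) | CC(C)(C)[Si](C)(C)OC[C@](C)(COCc1ccc(OC)cc1)[C@@H]2[C@@H](C(=O)OC)[C@](C)(C(=C)[Si](C)(C)C)[C@H]2C(C)=C | intermediate
26 | N-methoxy-N-methylamide corresponding to 25 | CC(C)(C)[Si](C)(C)OC[C@](C)(COCc1ccc(OC)cc1)[C@@H]2[C@@H](C(=O)N(C)OC)[C@](C)(C(=C)[Si](C)(C)C)[C@H]2C(C)=C | intermediate
27 | vinylmagnesium bromide | C=C[Mg]Br | starting material
28 | vinyl ketone (C11–C(=O)CH=CH2, β) | CC(C)(C)[Si](C)(C)OC[C@](C)(COCc1ccc(OC)cc1)[C@@H]2[C@@H](C(=O)C=C)[C@](C)(C(=C)[Si](C)(C)C)[C@H]2C(C)=C | intermediate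
29 | bicyclo[3.1.1]hept-3-en-2-one (C1=O, C2=C3–CH3) with the C6 arm on C5 and CH3/1-silylvinyl on C10 | CC(C)(C)[Si](C)(C)OC[C@](C)(COCc1ccc(OC)cc1)[C@@H]2[C@H]3C(=O)C=C(C)[C@@H]2[C@@]3(C)C(=C)[Si](C)(C)C | intermediate
30 | epoxysilane: 29 with 2-(trimethylsilyl)oxiran-2-yl on C10 | CC(C)(C)[Si](C)(C)OC[C@](C)(COCc1ccc(OC)cc1)[C@@H]2[C@H]3C(=O)C=C(C)[C@@H]2[C@@]3(C)C4(CO4)[Si](C)(C)C | intermediate
31 | keto alcohol: acetyl on C10 (C9=O, C8H3), C7H2OH, C12–O-(4-methoxybenzyl) | OC[C@](C)(COCc1ccc(OC)cc1)[C@@H]2[C@H]3C(=O)C=C(C)[C@@H]2[C@@]3(C)C(C)=O | intermediate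
32 | keto aldehyde (C7H=O) | O=C[C@](C)(COCc1ccc(OC)cc1)[C@@H]2[C@H]3C(=O)C=C(C)[C@@H]2[C@@]3(C)C(C)=O | intermediate
33 | tricyclic β-hydroxy ketone (C7–OH, both epimers; C9=O) | COc1ccc(COC[C@]2(C)[C@@H]3[C@H]4C(=O)C=C(C)[C@@H]3[C@@]4(C)C(=O)CC2O)cc1 | intermediate
34 | tricyclic β-diketone (C7=O, C9=O), C12–O-(4-methoxybenzyl) | COc1ccc(COC[C@]2(C)[C@@H]3[C@H]4C(=O)C=C(C)[C@@H]3[C@@]4(C)C(=O)CC2=O)cc1 | intermediate
35 | hydroxymethyl β-diketone (C12–OH) | OC[C@]1(C)[C@@H]2[C@H]3C(=O)C=C(C)[C@@H]2[C@@]3(C)C(=O)CC1=O | intermediate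
36 | triol (C12–OH, 7R-OH, 9R-OH) | OC[C@]1(C)[C@@H]2[C@H]3C(=O)C=C(C)[C@@H]2[C@@]3(C)[C@H](O)C[C@H]1O | intermediate
37 | C12,C7-acetonide of 36 (C9–OH free) | CC1(C)OC[C@]2(C)[C@@H]3[C@H]4C(=O)C=C(C)[C@@H]3[C@@]4(C)[C@H](O)C[C@H]2O1 | intermediate
38 | 3-methylbut-2-enoyl chloride | CC(C)=CC(=O)Cl | starting material
39 | C9 3-methylbut-2-enoate of acetonide 37 | CC1(C)OC[C@]2(C)[C@@H]3[C@H]4C(=O)C=C(C)[C@@H]3[C@@]4(C)[C@H](OC(=O)C=C(C)C)C[C@H]2O1 | intermediate
40 | C9 3-methylbut-2-enoate with free C12–OH and C7–OH | OC[C@]1(C)[C@@H]2[C@H]3C(=O)C=C(C)[C@@H]2[C@@]3(C)[C@H](OC(=O)C=C(C)C)C[C@H]1O | intermediate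
41 | angelic acid, (Z)-2-methylbut-2-enoic acid | C/C=C(/C)C(=O)O | starting material
42 | (Z)-2-methylbut-2-enoic 2,4,6-trichlorobenzoic anhydride | C/C=C(/C)C(=O)OC(=O)c1c(Cl)cc(Cl)cc1Cl | intermediate
43 | C12 angelate, C9 3-methylbut-2-enoate, free C7–OH | C/C=C(/C)C(=O)OC[C@]1(C)[C@@H]2[C@H]3C(=O)C=C(C)[C@@H]2[C@@]3(C)[C@H](OC(=O)C=C(C)C)C[C@H]1O | intermediate
44 | CNP0179010.1: (4R,5S,6S,7R,9R,10R,11R) C12 angelate, C9 3-methylbut-2-enoate, C7 acetate | C/C=C(/C)C(=O)OC[C@]1(C)[C@@H]2[C@H]3C(=O)C=C(C)[C@@H]2[C@@]3(C)[C@H](OC(=O)C=C(C)C)C[C@H]1OC(C)=O | target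

Totals and risks

Total step count: 26. Longest linear sequence: 26 steps, from 1 to 44.

The three steps most likely to fail:

First, step 15 (ring-closing metathesis). Both olefins initiate slowly, and bridging the cyclobutane adds ring strain, so the catalyst may give cross-metathesis oligomers or leave the diene unchanged. The fallback sets out from 26 and returns at 29. i-Bu2AlH reduces the Weinreb amide to the C11 β-aldehyde F1. Me2AlCl then promotes an intramolecular carbonyl-ene reaction, in which the isopropenyl CH2 attacks the aldehyde and a methyl hydrogen is transferred, closing the six-membered ring as the exo-methylene alcohol F2. Dess–Martin oxidation gives the β,γ-unsaturated ketone F3, and DBU moves the double bond into conjugation to give enone 29.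

Second, step 18 (aldol closure of the seven-membered ring). The aldolate may revert by retro-aldol or dehydrate, or deprotonation may occur at the γ-methyl of the enone instead of C8, so the ring does not close cleanly. The fallback sets out from 32 and returns at 34. NaClO2 with 2-methylbut-2-ene (Pinnick oxidation) converts the aldehyde into the keto acid F4, and 1,1'-carbonyldiimidazole turns it into the acyl imidazolide F5. Two equivalents of LiN(SiMe3)2 then effect an intramolecular Claisen-type C-acylation of the methyl ketone enolate, giving β-diketone 34 directly and irreversibly as its enolate.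

Third, step 21 (double directed reduction). Hydride delivery may stop after the first reduction, or lose facial control at C9 if the enolisable β-diketone ties up the borohydride as a boron chelate; retro-aldol loss of the hydroxymethyl group may also compete. The fallback sets out from 35 and returns at 44. Chlorodiisopropylsilane and imidazole give the O12 diisopropylsilyl ether F6, which carries an Si–H bond. Catalytic SnCl4 triggers a silicon-tethered intramolecular hydrosilylation that reduces only C7, from the face of the CH2O arm, and locks O12 and O7 in the siladioxane ketone F7. HF·pyridine frees the dihydroxy ketone F8, and Yamaguchi esterification with angelic acid acylates the primary hydroxyl to give the angelate hydroxy ketone F9. An Evans–Tishchenko reduction with acetaldehyde and catalytic SmI2 then transfers acetyl to O7 while delivering hydride to C9 anti, giving the C7 acetate with free C9 hydroxyl F10. Acylation with 3-methylbut-2-enoyl chloride, pyridine and DMAP gives 44.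

Further compounds
F1 | step 15 | C11 β-aldehyde from reduction of 26 | CC(C)(C)[Si](C)(C)OC[C@](C)(COCc1ccc(OC)cc1)[C@@H]2[C@@H](C=O)[C@](C)(C(=C)[Si](C)(C)C)[C@H]2C(C)=C
F2 | step 15 | bicyclo[3.1.1]heptane alcohol with C1–OH and exocyclic C3=CH2 | CC(C)(C)[Si](C)(C)OC[C@](C)(COCc1ccc(OC)cc1)[C@@H]2[C@H]3C(O)CC(=C)[C@@H]2[C@@]3(C)C(=C)[Si](C)(C)C
F3 | step 15 | β,γ-unsaturated ketone (C1=O, exocyclic C3=CH2) | CC(C)(C)[Si](C)(C)OC[C@](C)(COCc1ccc(OC)cc1)[C@@H]2[C@H]3C(=O)CC(=C)[C@@H]2[C@@]3(C)C(=C)[Si](C)(C)C
F4 | step 18 | keto acid (C7 carboxylic acid) | OC(=O)[C@](C)(COCc1ccc(OC)cc1)[C@@H]2[C@H]3C(=O)C=C(C)[C@@H]2[C@@]3(C)C(C)=O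
F5 | step 18 | C7 acyl imidazolide | O=C(n1ccnc1)[C@](C)(COCc2ccc(OC)cc2)[C@@H]3[C@H]4C(=O)C=C(C)[C@@H]3[C@@]4(C)C(C)=O
F6 | step 21 | O12 diisopropylsilyl (Si–H) ether of 35 | CC(C)[SiH](C(C)C)OC[C@]1(C)[C@@H]2[C@H]3C(=O)C=C(C)[C@@H]2[C@@]3(C)C(=O)CC1=O
F7 | step 21 | O12,O7-diisopropylsilylene ketone (C9=O) | CC(C)[Si]1(C(C)C)OC[C@]2(C)[C@@H]3[C@H]4C(=O)C=C(C)[C@@H]3[C@@]4(C)C(=O)C[C@H]2O1
F8 | step 21 | dihydroxy ketone (C12–OH, 7R-OH, C9=O) | OC[C@]1(C)[C@@H]2[C@H]3C(=O)C=C(C)[C@@H]2[C@@]3(C)C(=O)C[C@H]1O
F9 | step 21 | C12 angelate hydroxy ketone | C/C=C(/C)C(=O)OC[C@]1(C)[C@@H]2[C@H]3C(=O)C=C(C)[C@@H]2[C@@]3(C)C(=O)C[C@H]1O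
F10 | step 21 | C12 angelate, C7 acetate, free 9R-OH | C/C=C(/C)C(=O)OC[C@]1(C)[C@@H]2[C@H]3C(=O)C=C(C)[C@@H]2[C@@]3(C)[C@H](O)C[C@H]1OC(C)=O
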